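The numbers in the tables were computed on assumed constants.

At its last reading, 3.00 min in, Tuesday's flask holds 8.2 % of left-handed product, while Sunday's flask, with half the coupling partner, needs 6.00 min for 8.0 %. Read as mean slopes these are 0.0437 M/min and 0.0213 M/min, so within the scatter the rate is twice as high for twice the partner.

common to all: left-handed substrate 0.80 M; right-handed substrate 0.80 M; catalyst 0.1 mol%
- Tuesday's: coupling partner 3 equiv; the very flask that is asked about, followed so far
- Sunday's: coupling partner 1.5 equiv; run made earlier
- flask: coupling partner 3.00 equiv

| run | time / min | left-handed product / % | left-handed substrate / % |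
|---|---|---|---|
| Tuesday's | 0.500 | 2.1 | 48.5 |
| Tuesday's | 1.00 | 2.7 | 46.7 |
| Tuesday's | 1.50 | 4.8 | 45.0 |
| Tuesday's | 2.00 | 5.5 | 43.5 |
| Tuesday's | 2.50 | 7.3 | 42.7 |
| Tuesday's | 3.00 | 8.2 | 41.7 |
| Sunday's | 0.417 | 0.6 | 49.3 |
| Sunday's | 1.33 | 2.4 | 47.9 |
| Sunday's | 2.00 | 3.0 | 47.1 |
| Sunday's | 3.00 | 4.5 | 45.6 |
| Sunday's | 5.00 | 7.2 | 43.2 |
| Sunday's | 6.00 | 8.0 | 42.6 |

(standard deviation of a reading: 0.5 percentage points)

- catalyst is single-handed; left-handed substrate and right-handed substrate are mirror images of each other, charged as a racemate, each of them at the stated concentration
- no earlier run changes the charge of catalyst; that part of a forecast is a guess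

- apparent order in catalyst when 30 % of the left-handed substrate and right-handed substrate together are converted (percent change of the rate of making left-handed product for one percent more catalyst charged)

I therefore draw the curve of the coupling partner in Tuesday's flask, which is the flask asked about, taking one partner for each substrate turned over. It starts at 2.40 M, more than the 1.60 M of the two substrates together, so the substrates are the limiting reagent, and with both substrates turned over in full this balance stands at 0.800 M, a third of the charge. At the 30 % conversion asked about stands my landmark, the partner left at that conversion, 1.92 M. The catalyst does not enter this balance, so in my reckoning the order compares rates at equal partner. No reading tests the catalyst, so I put no number of my own on the order.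

The forecast gives 1, between 0.7 and 1.15, and says plainly: “No run varies the catalyst, so its order is a guess”.

    catalyst ⇌ dormant form (K = 0.740, k = 0.00550 /s)
    coupling partner + catalyst + left-handed substrate → catalyst + left-handed product (k = 0.720 /M²/s)
    coupling partner + catalyst + right-handed substrate → catalyst + right-handed product (k = 0.250 /M²/s)
    coupling partner → decomposition product (k = 2.90 × 10⁻⁶ /s)

The flask gives an order of 1.0, inside the forecast's range, so one percent more catalyst charged means one percent more rate at that conversion, while at 6.00 min this flask holds 57.9 % of its catalyst charge as catalyst and 42.1 % as dormant form. The partner left gives a mean partner of 2.16 M on the way to that conversion, reached after 12.1 min. The same balance gives 4.56 M for a flask with twice the coupling partner, so, if the rate is taken as proportional to the partner, the ratio of means estimates the time to that conversion at 0.474 of this flask's, and the factor found for that flask is 0.429.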